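The lactone ring (ring B) is cut at C4–C4a and O2–C3. This exploits the ortho relationship on the hydroquinone ring (ring A) between C4a and the C8a carboxyl group: an ortho-bromobenzoic acid is a carbon electrophile at C4a flanked by an oxygen nucleophile, and both add across the terminal C=C (future C4=C3) of a 1,3-diene. A ligand-controlled palladium-catalysed arylative heteroannulation (carbopalladation, then intramolecular allylic carboxylation) should form the aryl–CH2 bond, the lactone C–O bond, ring B and the C3 stereocentre in one operation. The precursors are 3,6-bis(benzyloxy)-2-bromobenzoic acid and a chiral-pool (R)-hepta-4,6-dien-2-yl benzyl succinate; the remaining alkene is saturated during global debenzylation.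

Key step: step 5

Ring numbering used throughout is that of isochromen-1-one: C1 (C=O), O2, C3, C4, C4a, C5 to C8, C8a.

Assumption: the sense of asymmetric induction of the chiral phosphoramidite in step 5 cannot be assigned with certainty in advance; whichever antipode gives the (3S)-lactone in a trial run is the one used.

Step 1
Reactants: 1 2-bromobenzene-1,4-diol (bromohydroquinone)
Product: 2 1,4-bis(benzyloxy)-2-bromobenzene
Conditions: BnBr (2.3 equiv), K2CO3 (3 equiv), DMF, 60 °C
Reagents that add atoms: benzyl bromide, BrCc1ccccc1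
Why: Williamson ether synthesis, in which both phenoxides of 1 are alkylated by the reactive benzylic bromide under mild carbonate conditions and no other site can compete.

Step 2
Reactants: 2 1,4-bis(benzyloxy)-2-bromobenzene
Product: 4 3,6-bis(benzyloxy)-2-bromobenzoic acid, via aryllithium 3 (not isolated)
Conditions: LiN(i-Pr)2 (commercial solution, 1.15 equiv), THF, −78 °C, 1 h; CO2 (gas), −78 °C to rt; aq. HCl
Reagents that add atoms: carbon dioxide, O=C=O
Why: Directed ortho-metalation followed by carboxylation, in which the hydrogen at C3 of 2, lying between Br and OBn, is the most acidic, the lithium amide removes it without bromine–lithium exchange, and at −78 °C the ortho-bromoaryllithium should be trapped by CO2 before it loses LiBr.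

Step 3
Reactants: 5 (2R)-pent-4-yn-2-ol; 6 4-(benzyloxy)-4-oxobutanoic acid (monobenzyl succinate)
Product: 7 benzyl (2R)-pent-4-yn-2-yl butanedioate
Conditions: DCC (1.1 equiv), DMAP (10 mol %), CH2Cl2, 0 °C to rt
Reagents that add atoms: none
Why: Steglich esterification, in which the activated acid of 6 is attacked by the alcohol oxygen, so the (R) centre is carried over unchanged and the terminal alkyne is inert.

Step 4
Reactants: 7 benzyl (2R)-pent-4-yn-2-yl butanedioate; 8 bromoethene (vinyl bromide)
Product: 11 benzyl (2R,4E)-hepta-4,6-dien-2-yl butanedioate, via alkenylzirconocene chloride 9 (not isolated), via alkenylzinc chloride 10 (not isolated)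
Conditions: Cp2Zr(H)Cl (1.2 equiv), THF, rt, 30 min; ZnCl2 (1.2 equiv), 0 °C; 8 (1 M in THF, 1.5 equiv), Pd(PPh3)4 (5 mol %), rt
Reagents that add atoms: none
Why: Hydrozirconation followed by Negishi coupling, in which syn addition of Zr–H places zirconium on the terminal alkyne carbon and fixes the (E) geometry, which is retained through transmetalation to zinc and palladium-catalysed coupling with vinyl bromide, the terminal alkyne reacting with the hydride much faster than the two esters.

Step 5
Reactants: 4 3,6-bis(benzyloxy)-2-bromobenzoic acid; 11 benzyl (2R,4E)-hepta-4,6-dien-2-yl butanedioate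
Product: 12 benzyl (2R,4E)-5-[(3S)-5,8-bis(benzyloxy)-1-oxo-3,4-dihydro-1H-isochromen-3-yl]pent-4-en-2-yl butanedioate
Conditions: Pd2(dba)3 (2.5 mol %), (1,1'-binaphthalene-2,2'-diyl) N,N-bis(1-phenylethyl)phosphoramidite (10 mol %; both phenylethyl centres opposite in descriptor to the axis) of the handedness that delivers the (3S)-lactone, Cs2CO3 (2 equiv), 1,4-dioxane, 80 °C, argon
Reagents that add atoms: none
Why: Heteroannulation of a 1,3-diene by an ortho-halobenzoic acid (Larock type), run with a chiral ligand: zerovalent palladium inserts into the C–Br bond of the cesium salt of 4 to give a five-membered arylpalladium carboxylate chelate, syn-carbopalladation of the terminal vinyl group of 11 makes the aryl–CH2 bond (C4a–C4) and a π-allylpalladium carboxylate, and attack of the carboxylate on the proximal allyl terminus makes the O2–C3 bond and returns zerovalent palladium. The closest known reactions are the ligand-free annulation of dienes by o-iodobenzoic acid to 3-alkenyl-3,4-dihydroisocoumarins and the enantioselective variants of the same cascade with tethered phenol, alcohol and amine nucleophiles. Ring B closes as a six-membered lactone by intramolecular allylic substitution at the internal allyl terminus (6-exo with respect to the allyl unit, the alkene ending exocyclic and E), whereas closure at the distal terminus would need an eight-membered ring. The C3 stereocentre is set by the chiral phosphoramidite on palladium, which differentiates the faces of the equilibrating π-allyl intermediates in the C–O bond-forming event; the carbinol centre five atoms away exerts no control and is untouched. The step needs insertion at the monosubstituted alkene terminus (less hindered, and the only mode that gives a stabilised allyl, which also suppresses β-hydride elimination) and a single competent nucleophile, which is secured by capping the succinate as its benzyl ester and the phenols as benzyl ethers.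

Step 6
Reactants: 12 benzyl (2R,4E)-5-[(3S)-5,8-bis(benzyloxy)-1-oxo-3,4-dihydro-1H-isochromen-3-yl]pent-4-en-2-yl butanedioate
Product: 13 4-{[(2R)-5-[(3R)-5,8-dihydroxy-1-oxo-3,4-dihydro-1H-isochromen-3-yl]pentan-2-yl]oxy}-4-oxobutanoic acid
Conditions: H2 (1 atm), Pd/C (10 % palladium on carbon), EtOAc, rt; filtration and concentration under argon
Reagents that add atoms: none
Why: Catalytic hydrogenation with hydrogenolysis, in which the disubstituted alkene is saturated and the two aryl benzyl ethers and the benzyl ester are cleaved over Pd/C in an aprotic solvent, where alkene saturation should outrun cleavage of the allylic lactone C–O bond; neither stereocentre is involved, and C3 changes its descriptor from S to R only because the substituent priorities change.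

Compound list
1 | 2-bromobenzene-1,4-diol (bromohydroquinone) | Oc1ccc(O)c(Br)c1 | starting material
2 | 1,4-bis(benzyloxy)-2-bromobenzene | Brc1cc(OCc2ccccc2)ccc1OCc1ccccc1 | intermediate
3 | [3,6-bis(benzyloxy)-2-bromophenyl]lithium | [Li]c1c(Br)c(OCc2ccccc2)ccc1OCc1ccccc1 | intermediate
4 | 3,6-bis(benzyloxy)-2-bromobenzoic acid | OC(=O)c1c(Br)c(OCc2ccccc2)ccc1OCc1ccccc1 | intermediate
5 | (2R)-pent-4-yn-2-ol | C[C@H](CC#C)O | starting material
6 | 4-(benzyloxy)-4-oxobutanoic acid (monobenzyl succinate) | OC(=O)CCC(=O)OCc1ccccc1 | starting material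
7 | benzyl (2R)-pent-4-yn-2-yl butanedioate | C[C@H](CC#C)OC(=O)CCC(=O)OCc1ccccc1 | intermediate
8 | bromoethene (vinyl bromide) | C=CBr | starting material
9 | chlorobis(cyclopentadienyl)[(1E,4R)-4-{[4-(benzyloxy)-4-oxobutanoyl]oxy}pent-1-en-1-yl]zirconium | C[C@H](C/C=C/[Zr](Cl)(C1C=CC=C1)C1C=CC=C1)OC(=O)CCC(=O)OCc1ccccc1 | intermediate
10 | [(1E,4R)-4-{[4-(benzyloxy)-4-oxobutanoyl]oxy}pent-1-en-1-yl]zinc chloride | C[C@H](C/C=C/[Zn]Cl)OC(=O)CCC(=O)OCc1ccccc1 | intermediate
11 | benzyl (2R,4E)-hepta-4,6-dien-2-yl butanedioate | C[C@H](C/C=C/C=C)OC(=O)CCC(=O)OCc1ccccc1 | intermediate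
12 | benzyl (2R,4E)-5-[(3S)-5,8-bis(benzyloxy)-1-oxo-3,4-dihydro-1H-isochromen-3-yl]pent-4-en-2-yl butanedioate | C[C@H](C/C=C/[C@@H]1Cc2c(OCc3ccccc3)ccc(OCc3ccccc3)c2C(=O)O1)OC(=O)CCC(=O)OCc1ccccc1 | intermediate
13 | 4-{[(2R)-5-[(3R)-5,8-dihydroxy-1-oxo-3,4-dihydro-1H-isochromen-3-yl]pentan-2-yl]oxy}-4-oxobutanoic acid | C[C@H](CCC[C@@H]1Cc2c(O)ccc(O)c2C(=O)O1)OC(=O)CCC(=O)O | target

Total step count: 6. Longest linear sequence: 4 steps (1, 2, 5, 6 or 3, 4, 5, 6).

Steps most likely to fail

Step 5. Enantiofacial discrimination in the C–O bond-forming allylic substitution may be low with a carboxylate as the tethered nucleophile. Zerovalent palladium may also re-ionise the allylic lactone once formed, which would erode the C3 configuration, and slow oxidative addition into the doubly ortho-substituted C–Br bond would aggravate both. The fallback sets out from 4 and comes back at 13; it takes C3 from an enantiopure terminal epoxide whose C–O bond is never broken. Commercial (R)-propylene oxide is opened at its CH2 terminus with but-3-enylmagnesium bromide (CuI cat., THF, −30 °C) to give (2R)-hept-6-en-2-ol F1. Silylation (TBSCl, imidazole, DMF) gives tert-butyl{[(2R)-hept-6-en-2-yl]oxy}dimethylsilane F2. Epoxidation (mCPBA, CH2Cl2) gives the oxirane epimer mixture tert-butyldimethyl{[(2R)-5-(oxiran-2-yl)pentan-2-yl]oxy}silane F3. Hydrolytic kinetic resolution with (R,R)-N,N'-bis(3,5-di-tert-butylsalicylidene)cyclohexane-1,2-diaminocobalt acetate (trivalent cobalt, 0.5 mol %, H2O 0.55 equiv), the antipode that leaves (R)-alkyloxiranes unreacted, should give tert-butyldimethyl({(2R)-5-[(2R)-oxiran-2-yl]pentan-2-yl}oxy)silane F4. Acid 4 is converted with n-BuLi (2.1 equiv, THF, −95 °C) into lithium 3,6-bis(benzyloxy)-2-lithiobenzoate F5. This opens F4 at the CH2 terminus (BF3·OEt2, −78 °C) to give 3,6-bis(benzyloxy)-2-[(2R,6R)-6-{[tert-butyl(dimethyl)silyl]oxy}-2-hydroxyheptyl]benzoic acid F6. Treatment with p-TsOH (MeOH, then toluene, 60 °C) closes the lactone and removes the silyl group to give (3R)-5,8-bis(benzyloxy)-3-[(4R)-4-hydroxypentyl]-3,4-dihydro-1H-isochromen-1-one F7. Acylation with succinic anhydride (DMAP, pyridine) gives 4-{[(2R)-5-[(3R)-5,8-bis(benzyloxy)-1-oxo-3,4-dihydro-1H-isochromen-3-yl]pentan-2-yl]oxy}-4-oxobutanoic acid F8, and hydrogenolysis (H2, Pd/C, EtOAc) gives 13.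

Step 6. Hydrogenolysis of the allylic lactone C–O bond (C3–O2) may compete with saturation of the alkene during the first minutes on palladium, which would open ring B. The fallback sets out from 12 and comes back at 13. The alkene is first reduced without a metal by diimide (2-nitrobenzenesulfonylhydrazide, Et3N, CH2Cl2, rt) to give benzyl (2R)-5-[(3R)-5,8-bis(benzyloxy)-1-oxo-3,4-dihydro-1H-isochromen-3-yl]pentan-2-yl butanedioate F9, in which the lactone C–O bond is no longer allylic. Hydrogenolysis (H2, Pd/C, EtOAc) then removes the three benzyl groups to give 13.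

Step 4. The zirconium hydride may attack the ester carbonyls in competition with the alkyne, and incomplete zirconium-to-zinc transmetalation would end in protodemetalation to the terminal alkene. The fallback sets out from 7 and comes back at 11. Hydroboration with pinacolborane (dicyclohexylborane 5 mol %, neat, rt) should give the isolable alkenylboronate benzyl (2R,4E)-5-(4,4,5,5-tetramethyl-1,3,2-dioxaborolan-2-yl)pent-4-en-2-yl butanedioate F10. Suzuki–Miyaura coupling of F10 with 8 (Pd(dppf)Cl2, K3PO4, THF/H2O, 40 °C) then gives 11.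

Further compounds
F1 | step 5 | (2R)-hept-6-en-2-ol | C[C@H](CCCC=C)O
F2 | step 5 | tert-butyl{[(2R)-hept-6-en-2-yl]oxy}dimethylsilane | C[C@H](CCCC=C)O[Si](C)(C)C(C)(C)C
F3 | step 5 | tert-butyldimethyl{[(2R)-5-(oxiran-2-yl)pentan-2-yl]oxy}silane (epimer mixture at the oxirane) | C[C@H](CCCC1CO1)O[Si](C)(C)C(C)(C)C
F4 | step 5 | tert-butyldimethyl({(2R)-5-[(2R)-oxiran-2-yl]pentan-2-yl}oxy)silane | C[C@H](CCC[C@@H]1CO1)O[Si](C)(C)C(C)(C)C
F5 | step 5 | lithium 3,6-bis(benzyloxy)-2-lithiobenzoate | [Li]OC(=O)c1c([Li])c(OCc2ccccc2)ccc1OCc1ccccc1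
F6 | step 5 | 3,6-bis(benzyloxy)-2-[(2R,6R)-6-{[tert-butyl(dimethyl)silyl]oxy}-2-hydroxyheptyl]benzoic acid | C[C@H](CCC[C@@H](O)Cc1c(OCc2ccccc2)ccc(OCc2ccccc2)c1C(O)=O)O[Si](C)(C)C(C)(C)C
F7 | step 5 | (3R)-5,8-bis(benzyloxy)-3-[(4R)-4-hydroxypentyl]-3,4-dihydro-1H-isochromen-1-one | C[C@H](CCC[C@@H]1Cc2c(OCc3ccccc3)ccc(OCc3ccccc3)c2C(=O)O1)O
F8 | step 5 | 4-{[(2R)-5-[(3R)-5,8-bis(benzyloxy)-1-oxo-3,4-dihydro-1H-isochromen-3-yl]pentan-2-yl]oxy}-4-oxobutanoic acid | C[C@H](CCC[C@@H]1Cc2c(OCc3ccccc3)ccc(OCc3ccccc3)c2C(=O)O1)OC(=O)CCC(=O)O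
F9 | step 6 | benzyl (2R)-5-[(3R)-5,8-bis(benzyloxy)-1-oxo-3,4-dihydro-1H-isochromen-3-yl]pentan-2-yl butanedioate | C[C@H](CCC[C@@H]1Cc2c(OCc3ccccc3)ccc(OCc3ccccc3)c2C(=O)O1)OC(=O)CCC(=O)OCc1ccccc1
F10 | step 4 | benzyl (2R,4E)-5-(4,4,5,5-tetramethyl-1,3,2-dioxaborolan-2-yl)pent-4-en-2-yl butanedioate | C[C@H](C/C=C/B1OC(C)(C)C(C)(C)O1)OC(=O)CCC(=O)OCc1ccccc1
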